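**Assumptions (one line each):** (S)-eriodictyol is treated as a commercial, citrus-derived chiral starting material. The regiochemistry of nucleophilic addition to the eriodictyol o-quinone is assumed to follow that of dopa-quinone, where thiols add at C5′ and then C2′ (1,6-additions).

## Retrosynthetic overview
1. Sigmoidin A (**1**) ⇒ two allyl→prenyl cross-metatheses on 2′,5′-diallyl-eriodictyol (**2**), using 2-methyl-2-butene (**5**).
2. **2** ⇒ (S)-eriodictyol (**3**) + allyltrimethylsilane (**4**). The catechol is oxidised anodically to the o-quinone, and two Sakurai-type 1,6-allylations occur at C5′ and C2′, which are the positions ortho to each catechol OH and away from C6′.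
3. No ring is formed in the sequence. The chromanone and the B ring both come from **3**, and the C2 (S) centre is carried through untouched.

## Route

**Step 1**
Reactants: **3** (2S)-eriodictyol; **4** allyltrimethylsilane
Product: **2** (2S)-2-(2,5-diallyl-3,4-dihydroxyphenyl)-5,7-dihydroxychroman-4-one
Conditions: undivided cell, carbon-felt anode, Pt cathode, constant current (about 3 mA/cm²), 0.1 M LiClO4, HFIP/MeCN 1:4, **4** (10 equiv, added in portions), N2, 25 °C, about 4.5 F/mol
Reagents that add atoms: allyltrimethylsilane, C=CC[Si](C)(C)C (two allyl groups; the SiMe3 ends up as Me3SiOCH(CF3)2)
Why: Proposed new method: anodic oxidation of the catechol (Eox about 0.5 V, far below that of the phloroglucinol A ring or the allylsilane) gives the 3′,4′-o-quinone. HFIP and Li⁺ activate it toward Hosomi–Sakurai attack by the allylsilane at the vinylogous (1,6) position C5′. The β-silyl cation loses Me3Si⁺ and the dienone-ol tautomerises back to a catechol. That more electron-rich catechol is re-oxidised and allylated at C2′, the only remaining 1,6-position, which gives the 2′,5′-pattern. The closest known reactions are Sakurai allylation of p-quinones, thiol 1,6-addition to dopa-quinone, and anodic catechol→o-quinone trapping. No new stereocentre forms, and the conditions are non-basic, so C2 is not racemised by retro-oxa-Michael ring opening.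

**Step 2**
Reactants: **2**; **5** 2-methyl-2-butene
Product: **1** sigmoidin A
Conditions: Hoveyda–Grubbs II (10 mol%), **5** (30 equiv), CH2Cl2, sealed tube, 40 °C, 16 h
Reagents that add atoms: 2-methyl-2-butene, CC=C(C)C (supplies the isopropylidene ends; propene is lost)
Why: Olefin cross-metathesis converts each terminal ArCH2CH=CH2 into ArCH2CH=CMe2, because the excess trisubstituted alkene drives the exchange. The ketone, phenols, and benzylic ether stereocentre are untouched, and C2 is not epimerised under these neutral conditions.

**Final checks**
- Atom balance: **3** C15H12O6 → **2** C21H20O6 (two H replaced by two C3H5) → **1** C25H28O6.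
- Ring sizes and substituents: the product has the 5,7-dihydroxychroman-4-one core and a B ring with 3′,4′-OH, 2′- and 5′-prenyl and 6′-H, matching the target SMILES.
- Stereochemistry: C2 is (S) in **3** (checked by CIP analysis of the SMILES), is never a reacting centre, and is (S) in **1**.

## Compound list
1 | sigmoidin A | CC(C)=CCc1cc([C@@H]2CC(=O)c3c(O)cc(O)cc3O2)c(CC=C(C)C)c(O)c1O | target
2 | (2S)-2-(2,5-diallyl-3,4-dihydroxyphenyl)-5,7-dihydroxychroman-4-one | C=CCc1cc([C@@H]2CC(=O)c3c(O)cc(O)cc3O2)c(CC=C)c(O)c1O | intermediate
3 | (2S)-eriodictyol | O=C1C[C@@H](c2ccc(O)c(O)c2)Oc2cc(O)cc(O)c12 | starting material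
4 | allyltrimethylsilane | C=CC[Si](C)(C)C | starting material
5 | 2-methyl-2-butene | CC=C(C)C | starting material

## Totals
Total steps: 2. Longest linear sequence: 2.

## Three most likely failure points
The route has only two steps, so two of the three points fall within step 1.

1. **Step 1, first allylation (the proposed new step).** Selectivity for C5′ over C6′ (1,4-addition) may be poor, A-ring/quinone coupling may occur, and the allylsilane may be protodesilylated by anodic acid.
   - Fallback: run it stepwise with chemical oxidation. Oxidise with IBX, allylate the isolated o-quinone with allylTMS under Sc(OTf)3, reduce with Na2S2O4, separate the 5′-allyl isomer, and repeat.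
2. **Step 1, second allylation at C2′.** This position is flanked by the C2 substituent and the 3′-OH, so the reaction may stall at the 5′-mono-allyl compound or over-oxidise.
   - Fallback: isolate 5′-allyl-eriodictyol and run the second round on the separately generated o-quinone (Ag2O, then allyl-Bpin/HFIP) with stoichiometric control of the charge.
3. **Step 2, cross-metathesis on the free catechol.** The free catechol may poison the Ru catalyst, and allyl→propenyl isomerisation is a competing pathway.
   - Fallback: peracetylate the phenols (Ac2O, pyridine), run the metathesis on the acetate, then remove the acetates under mild non-basic conditions (hydrazine acetate, DMF) to protect the C2 centre.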